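**Retrosynthetic overview**
1. No ring is formed: both benzene rings are bought, and the only bond joining them, the diaryl ether C–O bond, is made last.
2. Ring A: 3,5-dibromosalicylaldehyde 1 → methyl ether 2 → (formate 3) → 3,5-dibromo-2-methoxyphenol 4, a formyl-to-hydroxyl exchange.
3. Ring B: 2-amino-5-bromophenol 5 → (diazonium salt 6) → ortho-quinone diazide 7, which already carries the ring B oxygen and bromine in the right places.
4. Key disconnection: target 8 ⇒ 4 + 7 by a proposed rhodium-carbenoid O–H insertion (new), which forms the aryl–O bond without activating any of the three C–Br bonds.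

Assumption: the target has no stereocentre and its diaryl ether axis rotates freely, so the "single enantiomer" is the achiral compound itself and no SMILES carries stereodescriptors.

**Route**

Step 1
Reactants: 1 3,5-dibromo-2-hydroxybenzaldehyde
Product: 2 3,5-dibromo-2-methoxybenzaldehyde
Conditions: MeI, K2CO3, DMF, 25 °C
Reagents that add atoms: iodomethane, CI
Why: Williamson ether synthesis; the acidic phenoxide is methylated by SN2 attack on MeI, and the aldehyde and aryl bromides are inert.

Step 2
Reactants: 2 3,5-dibromo-2-methoxybenzaldehyde
Product: 4 3,5-dibromo-2-methoxyphenol, via 3,5-dibromo-2-methoxyphenyl formate 3 (not isolated)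
Conditions: mCPBA, CH2Cl2, 40 °C; NaHCO3/Na2S2O3 wash; then K2CO3 (0.2 equiv), MeOH, 25 °C
Reagents that add atoms: meta-chloroperoxybenzoic acid (mCPBA), OOC(=O)c1cccc(Cl)c1
Why: Baeyer–Villiger (Dakin-type) oxidation; the ortho-methoxy group favours aryl over hydride migration in the Criegee adduct to give formate 3, which base-catalysed methanolysis cleaves to the phenol.

Step 3
Reactants: 5 2-amino-5-bromophenol
Product: 7 3-bromo-6-diazocyclohexa-2,4-dien-1-one, via 4-bromo-2-hydroxybenzenediazonium chloride 6 (not isolated)
Conditions: NaNO2, 2 M HCl, 0 °C; then NaHCO3 to pH 7, CH2Cl2 extraction, 0 °C, dark (used the same day as a dried CH2Cl2 solution, never concentrated to dryness)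
Reagents that add atoms: sodium nitrite, [Na+].[O-]N=O; hydrogen chloride, Cl (supplies only the chloride counter-ion of intermediate 6)
Why: Diazotisation of a primary arylamine; neutralisation deprotonates the acidic ortho-hydroxy diazonium ion (pKa about 4) to the neutral quinone diazide, which partitions into CH2Cl2 and is kept cold, dark and in solution because it is light- and shock-sensitive.

Step 4
Reactants: 4 3,5-dibromo-2-methoxyphenol; 7 3-bromo-6-diazocyclohexa-2,4-dien-1-one
Product: 8 5-bromo-2-(3,5-dibromo-2-methoxyphenoxy)phenol
Conditions: Rh2(esp)2 (1 mol %; esp = α,α,α′,α′-tetramethyl-1,3-benzenedipropionate), 4 (2 equiv), CH2Cl2, 35 °C, dark; 7 (CH2Cl2 solution) added by syringe pump over 4 h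
Reagents that add atoms: none
Why: Proposed new method: dirhodium-catalysed O–H insertion of an unstabilised, halogenated ortho-benzoquinone diazide into a free, electron-poor ortho-substituted phenol to forge an ortho-hydroxy diaryl ether, a substrate pairing for which this reactivity is, to the best of current knowledge, not demonstrated; the divalent-rhodium dimer Rh2(esp)2 expels N2 from 7 to give an electrophilic rhodium-bound quinoid carbene (a catalyst-bound transient), the hydroxyl oxygen of 4 attacks the carbene carbon, release of the metal re-aromatises ring B to an oxonium phenolate, and proton transfer from the oxonium to the phenolate oxygen gives 8 with the OH ortho and the Br para to the new C–O bond by construction; O-attack should beat C-arylation because ring A of 4 is deactivated and both open positions ortho and para to its OH are flanked by bromine, slow addition of 7 into excess 4 suppresses carbene dimerisation and a second insertion into the OH of 8, and the three C–Br bonds are safe because no low-valent metal capable of oxidative addition is present; the closest known reaction types are the O–H insertion of rhodium carbenoids from alpha-diazocarbonyl compounds into phenols and the rhodium-catalysed aryl transfer from quinone diazides to C–H bonds.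

**Compound list**
1 | 3,5-dibromo-2-hydroxybenzaldehyde (3,5-dibromosalicylaldehyde) | O=Cc1cc(Br)cc(Br)c1O | starting material
2 | 3,5-dibromo-2-methoxybenzaldehyde | COc1c(Br)cc(Br)cc1C=O | intermediate
3 | 3,5-dibromo-2-methoxyphenyl formate | COc1c(Br)cc(Br)cc1OC=O | intermediate
4 | 3,5-dibromo-2-methoxyphenol | COc1c(Br)cc(Br)cc1O | intermediate
5 | 2-amino-5-bromophenol | Nc1ccc(Br)cc1O | starting material
6 | 4-bromo-2-hydroxybenzenediazonium chloride | Oc1cc(Br)ccc1[N+]#N.[Cl-] | intermediate
7 | 3-bromo-6-diazocyclohexa-2,4-dien-1-one (5-bromo-2-diazoniophenolate) | [N-]=[N+]=C1C=CC(Br)=CC1=O | intermediate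
8 | 5-bromo-2-(3,5-dibromo-2-methoxyphenoxy)phenol (CNP0017937.0) | COc1c(Br)cc(Br)cc1Oc1ccc(Br)cc1O | target

**Step count**
Total steps: 4 (convergent). Longest linear sequence: 3 steps (steps 1, 2 and 4); the ring B branch is step 3 followed by step 4.

**Three steps most likely to fail, with fallbacks**

Step 4 (the proposed new O–H insertion). The risks are slow carbenoid formation from the diazonium-like quinone diazide, C-arylation of 4, carbene dimerisation and over-insertion into the product OH. The fallback uses only known chemistry; it sets out from 4 and comes back to the route at 8. Phenol 4 is heated with commercial 5-bromo-2-fluorobenzaldehyde (O=Cc1cc(Br)ccc1F) and K2CO3 in DMAc at 110 °C. Nucleophilic aromatic substitution of the fluoride, activated by the ortho-formyl group, gives 5-bromo-2-(3,5-dibromo-2-methoxyphenoxy)benzaldehyde F1. Baeyer–Villiger oxidation of F1 (mCPBA, CH2Cl2, 40 °C) gives 5-bromo-2-(3,5-dibromo-2-methoxyphenoxy)phenyl formate F2, which is methanolysed without isolation (K2CO3, MeOH, 25 °C) to 8.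

Step 3 (making and handling quinone diazide 7). The risks are azo coupling during diazotisation and decomposition of 7 on extraction or storage. The fallback avoids the neutral quinone diazide altogether; it sets out from 5 and comes back to the route at 8. Amine 5 is diazotised as before (NaNO2, aqueous HCl, 0 °C) to 6, and the acidic solution is treated directly with KI (0 to 25 °C) to give 5-bromo-2-iodophenol F3. Protection (MOMCl, iPr2NEt, CH2Cl2, 0 °C) gives 4-bromo-1-iodo-2-(methoxymethoxy)benzene F4. Ullmann-type coupling of F4 with phenol 4 (CuI, picolinic acid, K3PO4, DMSO, 80 °C), in which the aryl iodide reacts well ahead of the aryl bromides, gives 1,5-dibromo-3-[4-bromo-2-(methoxymethoxy)phenoxy]-2-methoxybenzene F5. Acetal cleavage (HCl, MeOH, 40 °C) then gives 8.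

Step 2 (Baeyer–Villiger oxidation of aldehyde 2). The risk is hydride migration to the benzoic acid, or a sluggish reaction, because the two bromines lower the migratory aptitude of the ring. The fallback removes the migrating hydrogen by switching to the aryl methyl ketone; it sets out from 2 and comes back to the route at 4. Addition of MeMgBr (THF, −78 °C) to 2 gives racemic 1-(3,5-dibromo-2-methoxyphenyl)ethan-1-ol F6, whose stereocentre is erased in the next operation. Oxidation (MnO2, CH2Cl2, 25 °C) gives 1-(3,5-dibromo-2-methoxyphenyl)ethan-1-one F7. Baeyer–Villiger oxidation with trifluoroperacetic acid (from trifluoroacetic anhydride and urea–hydrogen peroxide, CH2Cl2, 0 to 25 °C), in which aryl migrates in preference to methyl, gives 3,5-dibromo-2-methoxyphenyl acetate F8. Methanolysis (K2CO3, MeOH, 25 °C) then gives 4.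

Further compounds
F1 | step 4 | 5-bromo-2-(3,5-dibromo-2-methoxyphenoxy)benzaldehyde | COc1c(Br)cc(Br)cc1Oc1ccc(Br)cc1C=O
F2 | step 4 | 5-bromo-2-(3,5-dibromo-2-methoxyphenoxy)phenyl formate | COc1c(Br)cc(Br)cc1Oc1ccc(Br)cc1OC=O
F3 | step 3 | 5-bromo-2-iodophenol | Oc1cc(Br)ccc1I
F4 | step 3 | 4-bromo-1-iodo-2-(methoxymethoxy)benzene | COCOc1cc(Br)ccc1I
F5 | step 3 | 1,5-dibromo-3-[4-bromo-2-(methoxymethoxy)phenoxy]-2-methoxybenzene | COCOc1cc(Br)ccc1Oc1cc(Br)cc(Br)c1OC
F6 | step 2 | 1-(3,5-dibromo-2-methoxyphenyl)ethan-1-ol (racemic) | COc1c(Br)cc(Br)cc1C(C)O
F7 | step 2 | 1-(3,5-dibromo-2-methoxyphenyl)ethan-1-one | COc1c(Br)cc(Br)cc1C(C)=O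
F8 | step 2 | 3,5-dibromo-2-methoxyphenyl acetate | COc1c(Br)cc(Br)cc1OC(C)=O
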